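The trans-decalin is disconnected across ring B at C5–C10 and C8–C9. Ring A (C1–C5, C10) shares the C5–C10 fusion bond with ring B, and C8–C9 lies across ring B from it. An open chain carrying a C5=C6–C7=C8 silyloxydiene and a C9=C10 (E)-enal, joined by C1–C4, can therefore fold into both rings. One catalytic asymmetric intramolecular Diels–Alder reaction closes rings A and B and sets C5, C10 and C9 (and C8, erased later). The precursor is (2E,8E,10E)-3,7,7-trimethyl-11-(triisopropylsilyloxy)undeca-2,8,10-trienal, built from 3,3-dimethylglutaric anhydride. C11 is then extended with an enantiopure C12–C16 ylide, C8 is converted to the exocyclic methylene and C7 is oxidised last.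

Key step: step 11

Remarks on the chemistry (labdane numbering C1–C20 is used for every intermediate):
- Assumption: the enal binds the boron cation in the formyl C–H···O mode; on that model the (R)-configured catalyst leaves the C9 Si face open and gives the (5S,10S) series. The mirror-image catalyst is equally accessible if the sense proves opposite.
- Assumption: (R)-4-methyldihydrofuran-2(3H)-one (16) is bought as the single enantiomer.
- The dienol ether carries triisopropylsilyl, which should resist the cationic Lewis acid and chromatography better than smaller silyl groups. C8 is oxidised later, so its configuration is of no consequence.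
- The cycloadduct has no C12 and is therefore named as a 12-nordrim-6-en-11-al.

Step 1
Reactants: 1 3,3-dimethylglutaric anhydride
Product: 2 4,4-dimethyltetrahydro-2H-pyran-2-one
Conditions: NaBH4, THF, 0 °C to rt; then 6 M HCl, rt
Reagents that add atoms: none
Why: Borohydride reduction of one carbonyl of the cyclic anhydride followed by acid-induced lactonisation (anhydride-to-lactone reduction); the anhydride is symmetric, so no regiochemical or stereochemical issue arises.

Step 2
Reactants: 2 4,4-dimethyltetrahydro-2H-pyran-2-one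
Product: 3 4,4-dimethyltetrahydro-2H-pyran-2-ol
Conditions: i-Bu2AlH (DIBAL-H, 1.1 equiv), CH2Cl2, −78 °C; aq. KNaC4H4O6
Reagents that add atoms: none
Why: Partial DIBAL-H reduction of a lactone stops at the lactol because the tetrahedral aluminium hemiacetal persists at −78 °C until work-up.

Step 3
Reactants: 3 4,4-dimethyltetrahydro-2H-pyran-2-ol
Product: 4 3,3-dimethylhex-5-en-1-ol
Conditions: Ph3PCH3Br (2.5 equiv), KOtBu (2.4 equiv), THF, 0 °C to 60 °C
Reagents that add atoms: methyltriphenylphosphonium bromide, C[P+](c1ccccc1)(c1ccccc1)c1ccccc1.[Br-]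
Why: Wittig methylenation of the open hydroxy-aldehyde form of the lactol, which the non-stabilised ylide drains from the ring–chain equilibrium; the new CH2 becomes C1.

Step 4
Reactants: 5 ethyl acetoacetate
Product: 6 ethyl (2E)-3-(trifluoromethylsulfonyloxy)but-2-enoate
Conditions: Tf2O, aq. Me4NOH, hexanes, 5 °C
Reagents that add atoms: trifluoromethanesulfonic anhydride, O=S(=O)(OS(=O)(=O)C(F)(F)F)C(F)(F)F
Why: O-Triflation of the β-keto ester enolate; with the non-coordinating tetramethylammonium counter-ion the enolate is not chelated, so the (E)-enol triflate (triflate trans to the ester) should predominate.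

Step 5
Reactants: 4 3,3-dimethylhex-5-en-1-ol; 6 ethyl (2E)-3-(trifluoromethylsulfonyloxy)but-2-enoate
Product: 8 ethyl (2E)-9-hydroxy-3,7,7-trimethylnon-2-enoate, via alkylborane 7 (not isolated)
Conditions: 9-BBN-H (2.2 equiv), THF, 0 °C to rt; then 6, PdCl2(dppf) (5 mol %), AsPh3, Cs2CO3, DMF/H2O, rt
Reagents that add atoms: none
Why: Anti-Markovnikov hydroboration of the terminal alkene (one equivalent of borane is taken up by the hydroxyl group) and B-alkyl Suzuki–Miyaura coupling, which forms C1–C10 with retention of the vinyl triflate geometry and so fixes the (E)-C9=C10 bond.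

Step 6
Reactants: 8 ethyl (2E)-9-hydroxy-3,7,7-trimethylnon-2-enoate
Product: 9 ethyl (2E)-3,7,7-trimethyl-9-oxonon-2-enoate
Conditions: Dess–Martin periodinane, NaHCO3, CH2Cl2, 0 °C to rt
Reagents that add atoms: none
Why: Dess–Martin oxidation of an unhindered primary alcohol to the aldehyde (C6) under buffered conditions that leave the enoate untouched.

Step 7
Reactants: 9 ethyl (2E)-3,7,7-trimethyl-9-oxonon-2-enoate; 10 (triphenylphosphoranylidene)acetaldehyde
Product: 11 ethyl (2E,9E)-3,7,7-trimethyl-11-oxoundeca-2,9-dienoate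
Conditions: toluene, 80 °C
Reagents that add atoms: none
Why: Wittig olefination with the formyl-stabilised ylide adds C7–C8 as the (E)-enal; the product enal is less electrophilic than the saturated aldehyde, so a second homologation should be slow.

Step 8
Reactants: 11 ethyl (2E,9E)-3,7,7-trimethyl-11-oxoundeca-2,9-dienoate
Product: 12 ethyl (2E,8E,10E)-3,7,7-trimethyl-11-(triisopropylsilyloxy)undeca-2,8,10-trienoate
Conditions: i-Pr3SiOTf, Et3N, CH2Cl2, −78 to 0 °C
Reagents that add atoms: triisopropylsilyl trifluoromethanesulfonate, CC(C)[Si](OS(=O)(=O)C(F)(F)F)(C(C)C)C(C)C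
Why: Silyl dienol ether formation by O-silylation of the enal and γ-deprotonation at C5; the s-trans enal gives the (E)-enol ether at C7=C8, the quaternary C4 enforces E at C5=C6, and the ester is not enolised by Et3N.

Step 9
Reactants: 12 ethyl (2E,8E,10E)-3,7,7-trimethyl-11-(triisopropylsilyloxy)undeca-2,8,10-trienoate
Product: 13 (2E,8E,10E)-3,7,7-trimethyl-11-(triisopropylsilyloxy)undeca-2,8,10-trien-1-ol
Conditions: i-Bu2AlH (2.3 equiv), CH2Cl2, −78 °C; aq. KNaC4H4O6
Reagents that add atoms: none
Why: DIBAL-H 1,2-reduction of the conjugated ester to the allylic alcohol; the aluminium hydride does not attack silyl enol ethers and the alkene geometries are untouched.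

Step 10
Reactants: 13 (2E,8E,10E)-3,7,7-trimethyl-11-(triisopropylsilyloxy)undeca-2,8,10-trien-1-ol
Product: 14 (2E,8E,10E)-3,7,7-trimethyl-11-(triisopropylsilyloxy)undeca-2,8,10-trienal
Conditions: MnO2, CH2Cl2, rt
Reagents that add atoms: none
Why: MnO2 oxidation of the primary allylic alcohol to the (E)-enal under neutral heterogeneous conditions, chosen to spare the acid-labile silyl dienol ether.

Step 11
Reactants: 14 (2E,8E,10E)-3,7,7-trimethyl-11-(triisopropylsilyloxy)undeca-2,8,10-trienal
Product: 15 (1R,2S,4aS,8aS)-5,5,8a-trimethyl-2-(triisopropylsilyloxy)-1,2,4a,5,6,7,8,8a-octahydronaphthalene-1-carbaldehyde (8β-triisopropylsilyloxy-12-nordrim-6-en-11-al)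
Conditions: (R)-3,3-diphenyl-1-(o-tolyl)tetrahydro-1H,3H-pyrrolo[1,2-c][1,3,2]oxazaborole (20 mol %), Tf2NH (17 mol %), CH2Cl2, −78 to −40 °C
Reagents that add atoms: none
Why: The cationic boron centre binds the formyl oxygen (with a formyl C–H···O contact to the ring oxygen) and lowers the enal LUMO, so that C5, the diene terminus with the largest HOMO coefficient, bonds to the β-carbon C10 in a concerted but asynchronous [4+2] cycloaddition in which C8–C9 closes slightly later. The closest known reaction type is the oxazaborolidinium-catalysed Diels–Alder reaction of α,β-unsaturated aldehydes, including type 1 intramolecular cases of trienals that give trans-fused bicycles. Ring A (C1–C5 and C10) closes in the fused mode through C5–C10 with the C1–C4 tether folded as a chair (6-exo with respect to C9=C10), and ring B (C5–C10) is the new cyclohexene, formed suprafacially on both partners through C5–C10 and C8–C9. The cis relation of the C9 formyl group to the C10 methyl group follows from the (E)-enal, the trans C5/C10 fusion from the endo transition state (formyl under the diene, tether anti), the C8 configuration from the (E)-enol ether, and the absolute sense from the catalyst, whose aryl group covers the C9 Re face so that the diene adds to the Si face. The step needs endo and facial selectivity and the fused regiochemistry: the four-carbon tether rules out the bridged mode, the polarity of diene and enal matches the tether, the C4 gem-dimethyl group favours the folded conformer, and the bulky silyl group suppresses silyl transfer and proton loss that would lead to open-chain Michael products.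

Step 12
Reactants: 16 (R)-4-methyldihydrofuran-2(3H)-one
Product: 18 methyl (3R)-4-iodo-3-methylbutanoate, via silyl ester 17 (not isolated)
Conditions: Me3SiI, CH2Cl2, rt; then MeOH, 0 to 40 °C
Reagents that add atoms: iodotrimethylsilane, C[Si](C)(C)I; methanol, CO
Why: Iodotrimethylsilane cleavage of the lactone (SN2 attack of iodide on the primary O–CH2 carbon of the O-silylated lactone, remote from the stereocentre) followed by acid-catalysed methanolysis of the silyl ester to the methyl ester.

Step 13
Reactants: 18 methyl (3R)-4-iodo-3-methylbutanoate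
Product: 19 [(2R)-4-methoxy-2-methyl-4-oxobutyl]triphenylphosphonium iodide
Conditions: PPh3, MeCN, 80 °C
Reagents that add atoms: triphenylphosphine, c1ccc(cc1)P(c1ccccc1)c1ccccc1
Why: Quaternisation of triphenylphosphine by the primary iodide (SN2) gives the phosphonium salt without touching the future C13 stereocentre.

Step 14
Reactants: 15 8β-triisopropylsilyloxy-12-nordrim-6-en-11-al; 19 [(2R)-4-methoxy-2-methyl-4-oxobutyl]triphenylphosphonium iodide
Product: 21 methyl (3R,4Z)-3-methyl-5-[(1R,2S,4aS,8aS)-5,5,8a-trimethyl-2-(triisopropylsilyloxy)-1,2,4a,5,6,7,8,8a-octahydronaphthalen-1-yl]pent-4-enoate, via ylide 20 (not isolated)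
Conditions: 19, NaN(SiMe3)2, THF, −78 to 0 °C; then 15, −78 °C to rt
Reagents that add atoms: none
Why: Wittig olefination of the C11 aldehyde with the non-stabilised ylide (the phosphonium C–H is far more acidic than the ester α-H) forms C11=C12, mainly Z; the geometry is immaterial because the alkene is hydrogenated next, and C13 arrives with its configuration fixed.

Step 15
Reactants: 21 Wittig product
Product: 22 methyl (3S)-3-methyl-5-[(1R,2S,4aS,8aS)-5,5,8a-trimethyl-2-(triisopropylsilyloxy)decahydronaphthalen-1-yl]pentanoate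
Conditions: H2 (4 atm), PtO2, EtOAc, rt
Reagents that add atoms: none
Why: Heterogeneous catalytic hydrogenation saturates the two disubstituted alkenes (C6=C7 and C11=C12) without creating stereocentres; platinum is preferred to palladium to limit double-bond migration toward C5 and allylic C–O hydrogenolysis.

Step 16
Reactants: 22 saturated silyl ether
Product: 23 methyl (3S)-5-[(1R,2S,4aS,8aS)-2-hydroxy-5,5,8a-trimethyldecahydronaphthalen-1-yl]-3-methylpentanoate
Conditions: Bu4NF, THF, rt to 50 °C
Reagents that add atoms: none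
Why: Fluoride-induced desilylation driven by Si–F bond formation frees the hindered axial C8 alcohol; no base-sensitive stereocentre is present at this stage.

Step 17
Reactants: 23 8β-alcohol
Product: 24 methyl (3S)-3-methyl-5-[(1R,4aS,8aS)-5,5,8a-trimethyl-2-oxodecahydronaphthalen-1-yl]pentanoate (methyl (13S)-8-oxo-17-norlabdan-15-oate)
Conditions: Dess–Martin periodinane, NaHCO3, CH2Cl2, rt
Reagents that add atoms: none
Why: Dess–Martin oxidation of the secondary alcohol gives the C8 ketone under buffered conditions; the C9 side chain is already equatorial, the thermodynamically preferred arrangement, so C9 is not at risk.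

Step 18
Reactants: 24 C8 ketone
Product: 25 methyl (3S)-3-methyl-5-[(1S,4aS,8aS)-5,5,8a-trimethyl-2-methylidenedecahydronaphthalen-1-yl]pentanoate (methyl (13S)-labd-8(17)-en-15-oate)
Conditions: Zn, CH2Br2, TiCl4, THF/CH2Cl2, 0 °C to rt
Reagents that add atoms: dibromomethane, BrCBr
Why: Takai–Lombardo methylenation converts hindered, enolisable ketones into methylene compounds without base, so C9 is not epimerised, the ester is untouched and no ester–ketone condensation can occur.

Step 19
Reactants: 25 exocyclic alkene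
Product: 26 methyl (3S)-5-[(1R,3R,4aS,8aS)-3-hydroxy-5,5,8a-trimethyl-2-methylidenedecahydronaphthalen-1-yl]-3-methylpentanoate (methyl (13S)-7α-hydroxylabd-8(17)-en-15-oate)
Conditions: SeO2 (0.5 equiv), t-BuOOH, CH2Cl2, 0 °C to rt
Reagents that add atoms: selenium dioxide, O=[Se]=O; tert-butyl hydroperoxide, CC(C)(C)OO
Why: SeO2/t-BuOOH allylic hydroxylation (ene reaction at C17 with loss of the axial 7α-H, then [2,3]-sigmatropic shift) should oxidise the C7 methylene in preference to the C9 methine and deliver oxygen axially on the α face, setting C7 as (R).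

Step 20
Reactants: 26 7α-alcohol
Product: 27 methyl (3S)-5-[(1R,3R,4aS,8aS)-3-acetoxy-5,5,8a-trimethyl-2-methylidenedecahydronaphthalen-1-yl]-3-methylpentanoate (methyl (13S)-7α-acetoxylabd-8(17)-en-15-oate)
Conditions: Ac2O, pyridine, DMAP (cat.), CH2Cl2, rt
Reagents that add atoms: acetic anhydride, CC(=O)OC(C)=O
Why: DMAP-catalysed acylation of the secondary allylic alcohol proceeds with retention at C7 and completes the target.

Compound list
1 | 3,3-dimethylglutaric anhydride | CC1(C)CC(=O)OC(=O)C1 | starting material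
2 | 4,4-dimethyltetrahydro-2H-pyran-2-one | CC1(C)CCOC(=O)C1 | intermediate
3 | 4,4-dimethyltetrahydro-2H-pyran-2-ol (racemic at the acetal carbon) | CC1(C)CCOC(O)C1 | intermediate
4 | 3,3-dimethylhex-5-en-1-ol | C=CCC(C)(C)CCO | intermediate
5 | ethyl acetoacetate | CCOC(=O)CC(C)=O | starting material
6 | ethyl (2E)-3-(trifluoromethylsulfonyloxy)but-2-enoate | CCOC(=O)/C=C(\C)OS(=O)(=O)C(F)(F)F | intermediate
7 | 9-[6-(9-borabicyclo[3.3.1]nonan-9-yloxy)-4,4-dimethylhexyl]-9-borabicyclo[3.3.1]nonane | CC(C)(CCCB1C2CCCC1CCC2)CCOB1C2CCCC1CCC2 | intermediate (not isolated)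
8 | ethyl (2E)-9-hydroxy-3,7,7-trimethylnon-2-enoate | CCOC(=O)/C=C(\C)CCCC(C)(C)CCO | intermediate
9 | ethyl (2E)-3,7,7-trimethyl-9-oxonon-2-enoate | CCOC(=O)/C=C(\C)CCCC(C)(C)CC=O | intermediate
10 | (triphenylphosphoranylidene)acetaldehyde | O=CC=P(c1ccccc1)(c1ccccc1)c1ccccc1 | starting material
11 | ethyl (2E,9E)-3,7,7-trimethyl-11-oxoundeca-2,9-dienoate | CCOC(=O)/C=C(\C)CCCC(C)(C)C/C=C/C=O | intermediate
12 | ethyl (2E,8E,10E)-3,7,7-trimethyl-11-(triisopropylsilyloxy)undeca-2,8,10-trienoate | CCOC(=O)/C=C(\C)CCCC(C)(C)/C=C/C=C/O[Si](C(C)C)(C(C)C)C(C)C | intermediate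
13 | (2E,8E,10E)-3,7,7-trimethyl-11-(triisopropylsilyloxy)undeca-2,8,10-trien-1-ol | OC/C=C(\C)CCCC(C)(C)/C=C/C=C/O[Si](C(C)C)(C(C)C)C(C)C | intermediate
14 | (2E,8E,10E)-3,7,7-trimethyl-11-(triisopropylsilyloxy)undeca-2,8,10-trienal | O=C/C=C(\C)CCCC(C)(C)/C=C/C=C/O[Si](C(C)C)(C(C)C)C(C)C | intermediate (key-step precursor)
15 | (1R,2S,4aS,8aS)-5,5,8a-trimethyl-2-(triisopropylsilyloxy)-1,2,4a,5,6,7,8,8a-octahydronaphthalene-1-carbaldehyde (8β-triisopropylsilyloxy-12-nordrim-6-en-11-al) | CC(C)[Si](C(C)C)(C(C)C)O[C@H]1C=C[C@H]2C(C)(C)CCC[C@]2(C)[C@H]1C=O | intermediate (key-step product)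
16 | (R)-4-methyldihydrofuran-2(3H)-one | C[C@H]1COC(=O)C1 | starting material
17 | trimethylsilyl (3R)-4-iodo-3-methylbutanoate | C[C@H](CC(=O)O[Si](C)(C)C)CI | intermediate (not isolated)
18 | methyl (3R)-4-iodo-3-methylbutanoate | C[C@H](CC(=O)OC)CI | intermediate
19 | [(2R)-4-methoxy-2-methyl-4-oxobutyl]triphenylphosphonium iodide | C[C@H](CC(=O)OC)C[P+](c1ccccc1)(c1ccccc1)c1ccccc1.[I-] | intermediate
20 | methyl (3R)-3-methyl-4-(triphenylphosphoranylidene)butanoate | C[C@H](CC(=O)OC)C=P(c1ccccc1)(c1ccccc1)c1ccccc1 | intermediate (not isolated)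
21 | methyl (3R,4Z)-3-methyl-5-[(1R,2S,4aS,8aS)-5,5,8a-trimethyl-2-(triisopropylsilyloxy)-1,2,4a,5,6,7,8,8a-octahydronaphthalen-1-yl]pent-4-enoate | CC(C)[Si](C(C)C)(C(C)C)O[C@H]1C=C[C@H]2C(C)(C)CCC[C@]2(C)[C@H]1/C=C\[C@H](C)CC(=O)OC | intermediate
22 | methyl (3S)-3-methyl-5-[(1R,2S,4aS,8aS)-5,5,8a-trimethyl-2-(triisopropylsilyloxy)decahydronaphthalen-1-yl]pentanoate | CC(C)[Si](C(C)C)(C(C)C)O[C@H]1CC[C@H]2C(C)(C)CCC[C@]2(C)[C@H]1CC[C@H](C)CC(=O)OC | intermediate
23 | methyl (3S)-5-[(1R,2S,4aS,8aS)-2-hydroxy-5,5,8a-trimethyldecahydronaphthalen-1-yl]-3-methylpentanoate | O[C@H]1CC[C@H]2C(C)(C)CCC[C@]2(C)[C@H]1CC[C@H](C)CC(=O)OC | intermediate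
24 | methyl (13S)-8-oxo-17-norlabdan-15-oate | O=C1CC[C@H]2C(C)(C)CCC[C@]2(C)[C@H]1CC[C@H](C)CC(=O)OC | intermediate
25 | methyl (13S)-labd-8(17)-en-15-oate | C=C1CC[C@H]2C(C)(C)CCC[C@]2(C)[C@H]1CC[C@H](C)CC(=O)OC | intermediate
26 | methyl (13S)-7α-hydroxylabd-8(17)-en-15-oate | C=C1[C@H](O)C[C@H]2C(C)(C)CCC[C@]2(C)[C@H]1CC[C@H](C)CC(=O)OC | intermediate
27 | methyl (13S)-7α-acetoxylabd-8(17)-en-15-oate (CNP0223602.1) | C=C1[C@H](OC(C)=O)C[C@H]2C(C)(C)CCC[C@]2(C)[C@H]1CC[C@H](C)CC(=O)OC | target

Total step count: 20. Longest linear sequence: 17 steps (steps 1–3, 5–11 and 14–20); steps 4, 12 and 13 prepare the two side fragments.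

Steps most likely to fail

1. Step 11 (cycloaddition). The silyl group may transfer to the activated aldehyde or be lost to traces of free acid, giving open-chain material. The β,β-disubstituted enal may also react too slowly below the temperature at which the catalyst decays, or the facial selectivity may be poor. Fallback, setting out from 14 and returning at 15: the trienal 14 is cyclised without any Lewis acid (toluene, 140 °C, BHT, base-washed glass) in a purely thermal intramolecular Diels–Alder reaction. This should give the trans-fused adduct as the racemate, that is 15 together with its mirror image, the (5R,10R)-adduct F1; any cis-fused isomer is removed. Reduction with NaBH4 gives the racemic primary alcohol, the (5S,10S)-alcohol F2 and its enantiomer F3. Esterification with (S)-2-methoxy-2-phenylacetic acid (DCC, DMAP) gives the diastereomeric esters, the (5S,10S)-ester F4 and the (5R,10R)-ester F5, which are separated by chromatography or crystallisation. Methanolysis of F4 (K2CO3, MeOH) returns F2, and Dess–Martin oxidation gives enantiopure 15.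

2. Step 14 (Wittig). Addition of the branched ylide to the neopentyl-type aldehyde next to the silyloxy group may be slow, which leaves time for base-induced enolisation toward C9 and loss of silanol across C8–C9. Fallback, setting out from 18 and 15 and returning at 22: the iodide 18 is treated with 1-phenyl-1H-tetrazole-5-thiol and K2CO3 to give the sulfide F6, which is oxidised with H2O2 and (NH4)6Mo7O24 to the sulfone F7. Julia–Kocienski olefination with 15 (KN(SiMe3)2 added to the mixture of both at −78 °C in DME, so that the base never meets the aldehyde alone) gives the (11E)-alkene F8. Hydrogenation under the conditions of step 15 then gives the same 22.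

3. Step 19 (allylic oxidation). The alcohol may be oxidised further to the enone, the ene reaction may occur at the C9 methine, or the α-facial selectivity may be incomplete. Fallback, setting out from 24 and returning at 26: the ketone 24 is deprotonated kinetically at C7 (LiN(SiMe3)2, THF, −78 °C) to the lithium enolate F9. This is hydroxylated in the same flask with 2-(phenylsulfonyl)-3-phenyloxaziridine from the less hindered α face to give the 7α-hydroxy ketone F10. Silylation (Et3SiOTf, 2,6-lutidine) gives the triethylsilyl ether F11, Takai–Lombardo methylenation as in step 18 gives the silyloxy alkene F12, and HF·pyridine releases 26.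

Further compounds
F1 | step 11 | (5R,8R,9S,10R)-8-triisopropylsilyloxy-12-nordrim-6-en-11-al (enantiomer of 15) | CC(C)[Si](C(C)C)(C(C)C)O[C@@H]1C=C[C@@H]2C(C)(C)CCC[C@@]2(C)[C@@H]1C=O
F2 | step 11 | 8β-triisopropylsilyloxy-12-nordrim-6-en-11-ol | CC(C)[Si](C(C)C)(C(C)C)O[C@H]1C=C[C@H]2C(C)(C)CCC[C@]2(C)[C@H]1CO
F3 | step 11 | enantiomer of F2 | CC(C)[Si](C(C)C)(C(C)C)O[C@@H]1C=C[C@@H]2C(C)(C)CCC[C@@]2(C)[C@@H]1CO
F4 | step 11 | (S)-2-methoxy-2-phenylacetate of F2 | CC(C)[Si](C(C)C)(C(C)C)O[C@H]1C=C[C@H]2C(C)(C)CCC[C@]2(C)[C@H]1COC(=O)[C@@H](OC)c1ccccc1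
F5 | step 11 | (S)-2-methoxy-2-phenylacetate of F3 | CC(C)[Si](C(C)C)(C(C)C)O[C@@H]1C=C[C@@H]2C(C)(C)CCC[C@@]2(C)[C@@H]1COC(=O)[C@@H](OC)c1ccccc1
F6 | step 14 | methyl (3R)-3-methyl-4-[(1-phenyl-1H-tetrazol-5-yl)sulfanyl]butanoate | C[C@H](CC(=O)OC)CSc1nnnn1-c1ccccc1
F7 | step 14 | methyl (3R)-3-methyl-4-[(1-phenyl-1H-tetrazol-5-yl)sulfonyl]butanoate | C[C@H](CC(=O)OC)CS(=O)(=O)c1nnnn1-c1ccccc1
F8 | step 14 | methyl (3R,4E)-3-methyl-5-[(1R,2S,4aS,8aS)-5,5,8a-trimethyl-2-(triisopropylsilyloxy)-1,2,4a,5,6,7,8,8a-octahydronaphthalen-1-yl]pent-4-enoate | CC(C)[Si](C(C)C)(C(C)C)O[C@H]1C=C[C@H]2C(C)(C)CCC[C@]2(C)[C@H]1/C=C/[C@H](C)CC(=O)OC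
F9 | step 19 | lithium 7-en-8-olate of 24 | [Li]OC1=CC[C@H]2C(C)(C)CCC[C@]2(C)[C@H]1CC[C@H](C)CC(=O)OC
F10 | step 19 | methyl (13S)-7α-hydroxy-8-oxo-17-norlabdan-15-oate | O=C1[C@H](O)C[C@H]2C(C)(C)CCC[C@]2(C)[C@H]1CC[C@H](C)CC(=O)OC
F11 | step 19 | methyl (13S)-8-oxo-7α-(triethylsilyloxy)-17-norlabdan-15-oate | O=C1[C@H](O[Si](CC)(CC)CC)C[C@H]2C(C)(C)CCC[C@]2(C)[C@H]1CC[C@H](C)CC(=O)OC
F12 | step 19 | methyl (13S)-7α-(triethylsilyloxy)labd-8(17)-en-15-oate | C=C1[C@H](O[Si](CC)(CC)CC)C[C@H]2C(C)(C)CCC[C@]2(C)[C@H]1CC[C@H](C)CC(=O)OC
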